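**Analysis of the target**

The target is (2S)-5,7,3',4'-tetrahydroxy-6-prenylflavanone. It is a chroman-4-one in which ring A (C4a, C5, C6, C7, C8, C8a) is a phloroglucinol nucleus, ring C (O1, C2, C3, C4) is a dihydropyranone, and ring B is a catechol attached at C2. The descriptor at C2 in the SMILES corresponds to S (priorities O1 > C1' > C3 > H); it is the only stereocentre. The feature that decides the strategy lies in ring A: C6 carries the 3-methylbut-2-enyl group between the C5 and C7 hydroxyls, C8 carries hydrogen, and O1 sits on C8a next to C8. In any precursor with a preformed phloroglucinol ring, C6 and C8 (or the two oxygens ortho to the acyl carbon) differ only through remote groups, so separating the 6-prenyl from the 8-prenyl series is the real difficulty. The C2 centre is labile: phenoxide formation or base opens ring C by a retro-oxa-Michael reaction to the 2'-hydroxychalcone, which recloses without control. The prenyl double bond rules out hydrogenolysis and strong acid (cyclisation onto O5 or O7 to a dimethylchroman), and the free catechol is easily oxidised. The synthesis must therefore place five substituents on ring A without ambiguity, set one stereocentre late and mildly, and unmask four phenols under near-neutral conditions.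

**Retrosynthetic reasoning**

18 to 17. The last operation should only unmask phenols. All three protecting groups of 17 are aryl silyl ethers. The one on O7 is not a protection step: it is the oxygen substituent that ynol ether 6 brings into ring A. The two on ring B are chosen to match it, so one buffered fluoride treatment frees 18 without base (ring opening at C2) or strong acid (prenyl cyclisation).

17 to 11 and 16. The C2–C1' bond is cut. In the forward direction boronic acid 16 adds to the C2=C3 bond of chromone 11 under an enantioselective palladium catalyst. Cutting here and not at O1–C2 means the stereocentre is made from a flat, achiral chromone in the last C–C bond-forming step, under base-free conditions, and ring B arrives as a simple boronic acid. All the difficulty of ring A is thereby concentrated in 11.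

11 to 3 and 6 (key disconnection). Ring A of 11 is cut at four of its six bonds: C4a–C5, C5–C6, C7–C8 and C8–C8a. What remains is the C4a=C8a bond, which is the C2=C3 bond of the 4-pyranone in 3, and the C6–C7 bond, which is the triple bond of 6. The forward reaction is a benzannulation of diazo ketone 3 with siloxyalkyne 6 (Wolff rearrangement, [2+2] cycloaddition, 4π opening, 6π closure). The cut is made here because the polarity of the partners dictates the substitution pattern:
- the ketene carbon becomes C5 and ends as the phenol peri to C4=O;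
- the alkyne carbon bearing prenyl becomes C6;
- the alkyne carbon bearing oxygen becomes C7;
- the former diazo carbon becomes C8–H.

The 6- versus 8-prenyl question is thus answered by the mechanism of ring construction. No phenol has to be differentiated, and the prenyl group is never introduced onto an aromatic ring. Setting C2 before this step was considered and rejected: a C2-substituted dihydro analogue of 3 would carry an acidic C3–H2 and a benzylic ether through chloride formation, diazo chemistry and irradiation, and would cost several more steps.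

3 to 1. The diazoacetyl group is traced to the carboxyl group of commercial acid 1 through acid chloride 2. The carboxyl carbon of 1 becomes C5 of the target and the added diazo carbon becomes C8.

6 to 4. The ynol ether is traced to commercial ester 4 by a one-flask ester homologation through ynolate 5, trapped on oxygen by a bulky silyl chloride. The prenyl group is carried in from the start as part of 4.

16 to 13 to 12. The boronic acid comes from aryl bromide 13 by bromine–lithium exchange and borylation, and 13 from commercial bromocatechol 12 by silylation.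

**Alternatives that were turned down**

Alternative 1: the textbook route, which cuts O1–C2 and the C2–C3 unit (Claisen–Schmidt condensation, then oxa-Michael closure).
- Forward key step: cyclisation of a 2'-hydroxychalcone such as (2E)-1-[2,6-dihydroxy-4-(methoxymethoxy)-3-(3-methylbut-2-en-1-yl)phenyl]-3-[3,4-bis(methoxymethoxy)phenyl]prop-2-en-1-one A1.
- Why turned down: in A1 two hydroxyls flank the acyl carbon. Closure through O2', next to the prenyl group, gives the 8-prenyl flavanone A2; only closure through O6' gives the 6-prenyl skeleton. Enforcing the right closure means protecting exactly the hindered, chelated hydroxyl between acyl and prenyl, which is the one that ordinary protection leaves free.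
- The closure is also reversible and gives a racemate. Catalytic asymmetric versions need an extra activating ester on the enone that must be removed afterwards.
- The outcome is a long protecting-group sequence ending in an acidic acetal cleavage next to a prenyl group, with neither regiochemistry nor configuration secured by the key step.

Alternative 2: cut the C6–C1'' bond (late prenylation of an intact (2S)-flavanone).
- Forward key step: aromatic Claisen rearrangement of the 5-O-allyl ether (2S)-5-(allyloxy)-2-[3,4-bis(tert-butyldimethylsilyloxy)phenyl]-7-[(tert-butyldimethylsilyl)oxy]-2,3-dihydro-4H-chromen-4-one A3 to the 6-allyl compound A4, then cross-metathesis to prenyl.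
- Why turned down: the regiochemistry is sound (C6 is the only free ortho position of O5), but the flavanone core must first be made enantioselectively with four phenols differentiated. Three further operations (etherification, rearrangement, metathesis) then serve only to attach five carbons, one of them a thermal step on a compound with a labile C2 centre.
- It builds no ring and sets no stereocentre, so it is kept only as a safety net.

Alternative 3: build ring A by Diels–Alder reaction and aromatisation, forming C4a–C5 and C8–C8a.
- Forward key step: cycloaddition of the 1,1,3-trioxygenated diene 1-methoxy-2-(3-methylbut-2-en-1-yl)-1,3-bis(trimethylsilyloxy)buta-1,3-diene A5 with 3-bromo-4H-pyran-4-one A6, then loss of HBr and methanol.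
- Why turned down: the C2=C3 bond of a 4-pyranone is a vinylogous ester with partial aromatic character and a poor dienophile for an electron-rich diene. The halogen activates it little, and the two enone double bonds of A6 compete.
- The tetrasubstituted ketene acetal terminus of A5 is hindered and hydrolytically fragile, and aromatisation needs two separate eliminations.
- The same bonds are formed more reliably by the ketene cascade, which needs no activating or leaving groups.

Key step: step 3

Assumption: the (R)-configured pyridine-oxazoline ligand is taken to deliver the aryl group to the chromone face that gives the (2S)-flavanone, by transfer of the facial sense of this ligand class with cyclic enones; if the sense is opposite, the (S)-ligand is used.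

**Route**

Step 1
Reactants: 1 4-oxo-4H-pyran-2-carboxylic acid (comanic acid)
Product: 3 2-(2-diazoacetyl)-4H-pyran-4-one, via acid chloride 2 (not isolated)
Conditions: 1-chloro-N,N,2-trimethylprop-1-en-1-amine, CH2Cl2, 0 °C to rt; then CH2N2 (3 equiv), Et2O, 0 °C
Reagents that add atoms: diazomethane, C=[N+]=[N-]
Why: Acylation of diazomethane by a non-enolisable acid chloride (first stage of the Arndt–Eistert sequence); the chloroenamine forms the chloride without HCl, so the pyranone is not turned into a hydroxypyrylium salt that diazomethane could O-methylate, and the second equivalent of diazomethane takes up the HCl of the acylation.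

Step 2
Reactants: 4 ethyl 4-methylpent-3-enoate
Product: 6 triisopropyl[(5-methylhex-4-en-1-yn-1-yl)oxy]silane, via lithium ynolate 5 (not isolated)
Conditions: CH2Br2, lithium 2,2,6,6-tetramethylpiperidide, THF, −78 °C; 4; then LiN(SiMe3)2, n-BuLi, −78 °C to rt; then TIPSCl, −78 to 0 °C
Reagents that add atoms: dibromomethane, BrCBr; chlorotriisopropylsilane, CC(C)[Si](Cl)(C(C)C)C(C)C
Why: Kowalski ester homologation: LiCHBr2 adds to the ester, deprotonation and bromine–lithium exchange give a carbenoid enolate whose 1,2-shift yields ynolate 5, and the bulky silyl chloride traps it on oxygen to give the siloxyalkyne and not a silylketene.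

Step 3
Reactants: 3 2-(2-diazoacetyl)-4H-pyran-4-one; 6 triisopropyl[(5-methylhex-4-en-1-yn-1-yl)oxy]silane (1.5 equiv)
Product: 11 5-hydroxy-6-(3-methylbut-2-en-1-yl)-7-[(triisopropylsilyl)oxy]-4H-chromen-4-one, via vinylketene 7 (not isolated), via cyclobutenone 8 (not isolated), via dienylketene 9 (not isolated), via cyclohexadienone 10 (not isolated)
Conditions: hν (365 nm), ClCH2CH2Cl, rt; then 80 °C
Reagents that add atoms: none
Why: Danheiser benzannulation in its diazo ketone form: irradiation of 3 expels N2 and, by Wolff rearrangement, pyranone C2 shifts to the diazo carbon to give vinylketene 7, whose vinyl unit is the pyranone C2=C3 bond. The ynol ether adds to the ketene in a [2+2] cycloaddition in which its nucleophilic carbon, the one bearing prenyl, bonds to the ketene carbonyl carbon, giving cyclobutenone 8. At 80 °C 8 opens reversibly (4π electrocyclic) to dienylketene 9, and ring A closes by a thermal 6π electrocyclisation (six-membered ring, disrotatory) between the ketene carbon and pyranone C3; dienone 10 then tautomerises to phenol 11, whose OH is held in a hydrogen bond to C4=O. The closest known reaction type is this same cascade between α,β-unsaturated or heteroaryl α-diazo ketones and triisopropylsiloxyalkynes, which gives 2-substituted resorcinol monosilyl ethers. No stereocentre remains: those of 8 and 10 vanish on aromatisation, and only the isomer of 9 with the pyranyl group cis to the ketene can close while the other returns through 8, so the isomers converge. The step needs three selectivities: the regiochemistry of the [2+2] step, secured by the polarisation of the ynol ether, which puts prenyl on C6 between the two oxygens and hydrogen on C8; the site of closure, secured because C3 is the only carbon ortho to the ketenyl substituent; and chemoselectivity, secured because the electron-rich alkyne is a far better ketenophile than the trisubstituted prenyl alkene. Irradiation at 365 nm should excite the diazo ketone only and not the 4-pyranone, whose own photochemistry needs shorter wavelengths.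

Step 4
Reactants: 12 4-bromobenzene-1,2-diol
Product: 13 4-bromo-1,2-bis(tert-butyldimethylsilyloxy)benzene
Conditions: TBSCl (2.3 equiv), imidazole, DMF, rt
Reagents that add atoms: tert-butyldimethylsilyl chloride, CC(C)(C)[Si](C)(C)Cl
Why: Standard silylation of both catechol hydroxyls; silyl ethers are chosen so that ring B is unmasked in the same fluoride step as O7.

Step 5
Reactants: 13 4-bromo-1,2-bis(tert-butyldimethylsilyloxy)benzene
Product: 16 [3,4-bis(tert-butyldimethylsilyloxy)phenyl]boronic acid, via aryllithium 14 (not isolated), via lithium triisopropoxyborate 15 (not isolated)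
Conditions: n-BuLi, THF, −78 °C; B(OiPr)3, −78 °C to rt; 1 M HCl to pH 5
Reagents that add atoms: triisopropyl borate, CC(C)OB(OC(C)C)OC(C)C; water, O
Why: Bromine–lithium exchange and borylation; the lithiated carbon is meta and para to the siloxy groups, so no ortho silyl migration can occur, and brief mild acid hydrolyses the borate without touching the aryl silyl ethers.

Step 6
Reactants: 11 5-hydroxy-6-(3-methylbut-2-en-1-yl)-7-[(triisopropylsilyl)oxy]-4H-chromen-4-one; 16 [3,4-bis(tert-butyldimethylsilyloxy)phenyl]boronic acid (2 equiv)
Product: 17 (2S)-2-[3,4-bis(tert-butyldimethylsilyloxy)phenyl]-5-hydroxy-6-(3-methylbut-2-en-1-yl)-7-[(triisopropylsilyl)oxy]-2,3-dihydro-4H-chromen-4-one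
Conditions: Pd(OCOCF3)2 (10 mol%), (R)-4-tert-butyl-2-(pyridin-2-yl)-4,5-dihydrooxazole (12 mol%), NH4PF6 (30 mol%), H2O (5 equiv), ClCH2CH2Cl, 60 °C
Reagents that add atoms: none
Why: Enantioselective conjugate addition of an arylboronic acid to a chromone with a cationic divalent palladium pyridine-oxazoline catalyst: the aryl–palladium species adds across C2=C3 from the face left open by the tert-butyl group of the ligand and the palladium enolate is protonated by water, so C2 is set by catalyst control without base and ring C cannot open; the hydrogen-bonded 5-OH should raise the electrophilicity of the enone.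

Step 7
Reactants: 17 (2S)-2-[3,4-bis(tert-butyldimethylsilyloxy)phenyl]-5-hydroxy-6-(3-methylbut-2-en-1-yl)-7-[(triisopropylsilyl)oxy]-2,3-dihydro-4H-chromen-4-one
Product: 18 (2S)-2-(3,4-dihydroxyphenyl)-5,7-dihydroxy-6-(3-methylbut-2-en-1-yl)-2,3-dihydro-4H-chromen-4-one
Conditions: Et3N·3HF (excess), THF, 0 °C to rt
Reagents that add atoms: none
Why: Fluoride cleavage of three aryl silyl ethers with a buffered, weakly acidic HF source; no phenoxide is formed that could open ring C to the chalcone and no strong acid is present that could cyclise the prenyl group onto O5 or O7, so C2 and the side chain should be untouched.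

**Compound list**

1 | 4-oxo-4H-pyran-2-carboxylic acid (comanic acid) | OC(=O)C1=CC(=O)C=CO1 | starting material
2 | 4-oxo-4H-pyran-2-carbonyl chloride | ClC(=O)C1=CC(=O)C=CO1 | intermediate
3 | 2-(2-diazoacetyl)-4H-pyran-4-one | [N-]=[N+]=CC(=O)C1=CC(=O)C=CO1 | intermediate
4 | ethyl 4-methylpent-3-enoate | CCOC(=O)CC=C(C)C | starting material
5 | lithium 5-methylhex-4-en-1-yn-1-olate | [Li+].[O-]C#CCC=C(C)C | intermediate
6 | triisopropyl[(5-methylhex-4-en-1-yn-1-yl)oxy]silane | CC(C)=CCC#CO[Si](C(C)C)(C(C)C)C(C)C | intermediate
7 | 2-(2-oxoethenyl)-4H-pyran-4-one (vinylketene) | O=C=CC1=CC(=O)C=CO1 | intermediate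
8 | 2-[3-(3-methylbut-2-en-1-yl)-4-oxo-2-[(triisopropylsilyl)oxy]cyclobut-2-en-1-yl]-4H-pyran-4-one (racemic) | CC(C)=CCC1=C(O[Si](C(C)C)(C(C)C)C(C)C)C(C1=O)C2=CC(=O)C=CO2 | intermediate
9 | (3E)-2-(3-methylbut-2-en-1-yl)-4-(4-oxo-4H-pyran-2-yl)-3-[(triisopropylsilyl)oxy]buta-1,3-dien-1-one | CC(C)=CCC(=C=O)/C(O[Si](C(C)C)(C(C)C)C(C)C)=C\C1=CC(=O)C=CO1 | intermediate
10 | 6-(3-methylbut-2-en-1-yl)-7-[(triisopropylsilyl)oxy]-4aH-chromene-4,5-dione (racemic) | CC(C)=CCC1=C(O[Si](C(C)C)(C(C)C)C(C)C)C=C2OC=CC(=O)C2C1=O | intermediate
11 | 5-hydroxy-6-(3-methylbut-2-en-1-yl)-7-[(triisopropylsilyl)oxy]-4H-chromen-4-one | CC(C)=CCc1c(O[Si](C(C)C)(C(C)C)C(C)C)cc2OC=CC(=O)c2c1O | intermediate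
12 | 4-bromobenzene-1,2-diol | Oc1ccc(Br)cc1O | starting material
13 | 4-bromo-1,2-bis(tert-butyldimethylsilyloxy)benzene | Brc1ccc(O[Si](C)(C)C(C)(C)C)c(O[Si](C)(C)C(C)(C)C)c1 | intermediate
14 | [3,4-bis(tert-butyldimethylsilyloxy)phenyl]lithium | [Li]c1ccc(O[Si](C)(C)C(C)(C)C)c(O[Si](C)(C)C(C)(C)C)c1 | intermediate
15 | lithium [3,4-bis(tert-butyldimethylsilyloxy)phenyl]tri(propan-2-yloxy)borate | [Li+].CC(C)O[B-](OC(C)C)(OC(C)C)c1ccc(O[Si](C)(C)C(C)(C)C)c(O[Si](C)(C)C(C)(C)C)c1 | intermediate
16 | [3,4-bis(tert-butyldimethylsilyloxy)phenyl]boronic acid | OB(O)c1ccc(O[Si](C)(C)C(C)(C)C)c(O[Si](C)(C)C(C)(C)C)c1 | intermediate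
17 | (2S)-2-[3,4-bis(tert-butyldimethylsilyloxy)phenyl]-5-hydroxy-6-(3-methylbut-2-en-1-yl)-7-[(triisopropylsilyl)oxy]-2,3-dihydro-4H-chromen-4-one | CC(C)=CCc1c(O[Si](C(C)C)(C(C)C)C(C)C)cc2c(c1O)C(=O)C[C@@H](c1ccc(O[Si](C)(C)C(C)(C)C)c(O[Si](C)(C)C(C)(C)C)c1)O2 | intermediate
18 | (2S)-2-(3,4-dihydroxyphenyl)-5,7-dihydroxy-6-(3-methylbut-2-en-1-yl)-2,3-dihydro-4H-chromen-4-one (CNP0408918.2) | CC(C)=CCc1c(O)cc2c(c1O)C(=O)C[C@@H](c1ccc(O)c(O)c1)O2 | target

**Step count and risk**

Total step count: 7. Longest linear sequence: 4 steps (1 to 3 to 11 to 17 to 18 through steps 1, 3, 6 and 7; the branch 12 to 13 to 16 to 17 to 18 is equally long).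

Least certain steps:

Step 3 (key step). What may go wrong: vinylketene 7 may be lost to dimerisation or to acylation of phenol already formed before it meets the ynol ether; the pyranone chromophore may photodegrade; or cyclobutenone 8 may decompose in place of opening. Fallback (ring A bought, prenyl placed by Claisen rearrangement and cross-metathesis), setting out from boronic acid 16 and returning at 17:
- Commercial 5,7-dihydroxy-4H-chromen-4-one is silylated at the unchelated 7-OH (TIPSCl, imidazole, DMF) to give 5-hydroxy-7-[(triisopropylsilyl)oxy]-4H-chromen-4-one F1.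
- Conjugate addition of 16 under the conditions of step 6 gives (2S)-2-[3,4-bis(tert-butyldimethylsilyloxy)phenyl]-5-hydroxy-7-[(triisopropylsilyl)oxy]-2,3-dihydro-4H-chromen-4-one F2.
- Mitsunobu etherification of the chelated 5-OH with allyl alcohol (PPh3, diisopropyl azodicarboxylate, THF) gives (2S)-5-(allyloxy)-2-[3,4-bis(tert-butyldimethylsilyloxy)phenyl]-7-[(triisopropylsilyl)oxy]-2,3-dihydro-4H-chromen-4-one F3.
- Aromatic Claisen rearrangement catalysed by Eu(fod)3, the tris(6,6,7,7,8,8,8-heptafluoro-2,2-dimethyloctane-3,5-dionate) of trivalent europium, in ClCH2CH2Cl at 80 °C moves the allyl group to C6, the only free ortho position, to give (2S)-6-allyl-2-[3,4-bis(tert-butyldimethylsilyloxy)phenyl]-5-hydroxy-7-[(triisopropylsilyl)oxy]-2,3-dihydro-4H-chromen-4-one F4.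
- Cross-metathesis with excess 2-methylbut-2-ene (second-generation Grubbs catalyst, CH2Cl2, 40 °C) converts allyl into prenyl and gives 17.

Step 6. What may go wrong: poor facial selectivity on this electron-rich, 6,7-disubstituted, chelated chromone, together with competing protodeboronation of the electron-rich boronic acid. Fallback (resolution in place of asymmetric induction), setting out from 11 and returning at 17:
- Addition of 16 to 11 with an achiral catalyst (Pd(OCOCF3)2, 2,2'-bipyridine, H2O, ClCH2CH2Cl, 60 °C) gives racemic 2-[3,4-bis(tert-butyldimethylsilyloxy)phenyl]-5-hydroxy-6-(3-methylbut-2-en-1-yl)-7-[(triisopropylsilyl)oxy]-2,3-dihydro-4H-chromen-4-one F5.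
- Asymmetric transfer hydrogenation with RuCl[(R,R)-TsDPEN](p-cymene) in HCO2H/Et3N, stopped near half conversion, is expected to reduce the (2R)-enantiomer to the cis alcohol (2R,4R)-2-[3,4-bis(tert-butyldimethylsilyloxy)phenyl]-6-(3-methylbut-2-en-1-yl)-7-[(triisopropylsilyl)oxy]-3,4-dihydro-2H-chromene-4,5-diol F6 and to leave the (2S)-ketone 17, which is separated by chromatography.

Step 2. What may go wrong: deprotonation of the doubly activated C2–H2 of the β,γ-unsaturated ester by the carbenoid or the amide bases in place of carbonyl addition, with migration of the double bond into conjugation. Fallback (ynolate by oxidation of an acetylide), setting out from 4 and returning at 5: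
- Reduction with i-Bu2AlH (CH2Cl2, −78 °C) gives 4-methylpent-3-enal F7.
- Dibromo-olefination (CBr4, PPh3, CH2Cl2, 0 °C) gives 1,1-dibromo-5-methylhexa-1,4-diene F8.
- n-BuLi (2 equiv, THF, −78 °C) gives (5-methylhex-4-en-1-yn-1-yl)lithium F9 by the Corey–Fuchs sequence.
- Oxygen transfer from lithium tert-butyl peroxide (t-BuOOLi, THF, −78 to 0 °C) gives ynolate 5, which is silylated as in step 2.

Step 1. What may go wrong: O-methylation of the pyranone carbonyl through its protonated form, or dipolar addition of diazomethane to the acyl-activated C2=C3 bond. Fallback (diazo transfer in place of diazomethane acylation), setting out from 2 and returning at 3: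
- Stille acylation of 2 with Me4Sn (PdCl2(PPh3)2 cat., THF, 65 °C) gives 2-acetyl-4H-pyran-4-one F10.
- LiN(SiMe3)2 (THF, −78 °C) then 2,2,2-trifluoroethyl trifluoroacetate gives 4,4,4-trifluoro-1-(4-oxo-4H-pyran-2-yl)butane-1,3-dione F11.
- Methanesulfonyl azide with Et3N and water in MeCN effects detrifluoroacetylative diazo transfer to give 3.

**Further compounds**

F1 | step 3 | 5-hydroxy-7-[(triisopropylsilyl)oxy]-4H-chromen-4-one | CC(C)[Si](Oc1cc(O)c2C(=O)C=COc2c1)(C(C)C)C(C)C
F2 | step 3 | (2S)-2-[3,4-bis(tert-butyldimethylsilyloxy)phenyl]-5-hydroxy-7-[(triisopropylsilyl)oxy]-2,3-dihydro-4H-chromen-4-one | CC(C)[Si](Oc1cc(O)c2C(=O)C[C@@H](c3ccc(O[Si](C)(C)C(C)(C)C)c(O[Si](C)(C)C(C)(C)C)c3)Oc2c1)(C(C)C)C(C)C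
F3 | step 3 | (2S)-5-(allyloxy)-2-[3,4-bis(tert-butyldimethylsilyloxy)phenyl]-7-[(triisopropylsilyl)oxy]-2,3-dihydro-4H-chromen-4-one | CC(C)[Si](Oc1cc(OCC=C)c2C(=O)C[C@@H](c3ccc(O[Si](C)(C)C(C)(C)C)c(O[Si](C)(C)C(C)(C)C)c3)Oc2c1)(C(C)C)C(C)C
F4 | step 3 | (2S)-6-allyl-2-[3,4-bis(tert-butyldimethylsilyloxy)phenyl]-5-hydroxy-7-[(triisopropylsilyl)oxy]-2,3-dihydro-4H-chromen-4-one | C=CCc1c(O[Si](C(C)C)(C(C)C)C(C)C)cc2c(c1O)C(=O)C[C@@H](c1ccc(O[Si](C)(C)C(C)(C)C)c(O[Si](C)(C)C(C)(C)C)c1)O2
F5 | step 6 | racemic 2-[3,4-bis(tert-butyldimethylsilyloxy)phenyl]-5-hydroxy-6-(3-methylbut-2-en-1-yl)-7-[(triisopropylsilyl)oxy]-2,3-dihydro-4H-chromen-4-one | CC(C)=CCc1c(O[Si](C(C)C)(C(C)C)C(C)C)cc2c(c1O)C(=O)CC(c1ccc(O[Si](C)(C)C(C)(C)C)c(O[Si](C)(C)C(C)(C)C)c1)O2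
F6 | step 6 | (2R,4R)-2-[3,4-bis(tert-butyldimethylsilyloxy)phenyl]-6-(3-methylbut-2-en-1-yl)-7-[(triisopropylsilyl)oxy]-3,4-dihydro-2H-chromene-4,5-diol | CC(C)=CCc1c(O[Si](C(C)C)(C(C)C)C(C)C)cc2c(c1O)[C@H](O)C[C@H](c1ccc(O[Si](C)(C)C(C)(C)C)c(O[Si](C)(C)C(C)(C)C)c1)O2
F7 | step 2 | 4-methylpent-3-enal | CC(C)=CCC=O
F8 | step 2 | 1,1-dibromo-5-methylhexa-1,4-diene | CC(C)=CCC=C(Br)Br
F9 | step 2 | (5-methylhex-4-en-1-yn-1-yl)lithium | [Li]C#CCC=C(C)C
F10 | step 1 | 2-acetyl-4H-pyran-4-one | CC(=O)C1=CC(=O)C=CO1
F11 | step 1 | 4,4,4-trifluoro-1-(4-oxo-4H-pyran-2-yl)butane-1,3-dione | O=C(CC(=O)C(F)(F)F)C1=CC(=O)C=CO1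
A1 | alternative 1 | (2E)-1-[2,6-dihydroxy-4-(methoxymethoxy)-3-(3-methylbut-2-en-1-yl)phenyl]-3-[3,4-bis(methoxymethoxy)phenyl]prop-2-en-1-one | COCOc1ccc(/C=C/C(=O)c2c(O)cc(OCOC)c(CC=C(C)C)c2O)cc1OCOC
A2 | alternative 1 | racemic 2-[3,4-bis(methoxymethoxy)phenyl]-5-hydroxy-7-(methoxymethoxy)-8-(3-methylbut-2-en-1-yl)-2,3-dihydro-4H-chromen-4-one | COCOc1ccc(C2CC(=O)c3c(O)cc(OCOC)c(CC=C(C)C)c3O2)cc1OCOC
A3 | alternative 2 | (2S)-5-(allyloxy)-2-[3,4-bis(tert-butyldimethylsilyloxy)phenyl]-7-[(tert-butyldimethylsilyl)oxy]-2,3-dihydro-4H-chromen-4-one | C=CCOc1cc(O[Si](C)(C)C(C)(C)C)cc2c1C(=O)C[C@@H](c1ccc(O[Si](C)(C)C(C)(C)C)c(O[Si](C)(C)C(C)(C)C)c1)O2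
A4 | alternative 2 | (2S)-6-allyl-2-[3,4-bis(tert-butyldimethylsilyloxy)phenyl]-7-[(tert-butyldimethylsilyl)oxy]-5-hydroxy-2,3-dihydro-4H-chromen-4-one | C=CCc1c(O[Si](C)(C)C(C)(C)C)cc2c(c1O)C(=O)C[C@@H](c1ccc(O[Si](C)(C)C(C)(C)C)c(O[Si](C)(C)C(C)(C)C)c1)O2
A5 | alternative 3 | 1-methoxy-2-(3-methylbut-2-en-1-yl)-1,3-bis(trimethylsilyloxy)buta-1,3-diene (mixture of double-bond isomers) | COC(O[Si](C)(C)C)=C(CC=C(C)C)C(O[Si](C)(C)C)=C
A6 | alternative 3 | 3-bromo-4H-pyran-4-one | O=C1C=COC=C1Br
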